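**Plan**

- Retrosynthesis: the butenolide is detached at C12–C13 (B-alkyl Suzuki coupling of a C9 vinyl group, C11=C12, made by methylenation of a C11 aldehyde). Ring B is then opened at C5–C10 and C8–C9 (intramolecular Diels–Alder), and the open chain is cut at C3–C4 (malonate alkylation) and C4=C5 (Knoevenagel).
- Enabling feature: ring B (C5–C10) is a cyclohexane with four contiguous stereocentres (C5, C10, C9, C8). Its C5/C10 edge is spanned by the C1–C4 chain of ring A, whose C4 is a malonate-type quaternary carbon, so ring B is a [4+2] retron with a built-in, gem-disubstituted four-atom tether.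
- Forward: an (E)-enoyl imide arm (C1–C3, C9–C11, C20) and a dienylidene malonate (C4–C8, C17–C19) are joined at C3–C4. One cycloaddition closes rings A and B together. C6=C7 is then saturated, the carbonyl groups are reduced, C11 becomes a vinyl group, and the finished butenolide ring is coupled on last.
- Stereochemistry: the (R)-4-benzyloxazolidinone fixes the absolute sense (dienophile face). The (E)-dienophile gives C20/C11 cis at C10/C9, the endo transition state gives the trans fusion at C5, and the (E,E)-diene delivers C8 with C17 axial (8-epi).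
- C8 is corrected later by base equilibration of the C17 aldehyde to the equatorial position. C4 carries two identical arms and is not stereogenic.

Key step: step 7

Remark: labdane numbering is used (C20 on C10, C18/C19 on C4, C17 on C8, C11–C12 chain on C9, C13–C16 butenolide), drawn with C20 α. H-5 and H-9 are then β, C11 is α, and C17 is β in the target and α in the 8-epi intermediates. Xc = (R)-4-benzyl-2-oxooxazolidin-3-yl; TBS = tert-butyldimethylsilyl. 3-[(tert-Butyldimethylsilyl)oxy]propanal and 3-bromofuran-2(5H)-one are taken to be purchasable.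

**Route**

Step 1
Reactants: 1 5-chloropent-1-yne
Product: 4 (E)-6-chloro-3-methylhex-2-enoic acid, via alkenylalane 2 (not isolated), via lithium alanate 3 (not isolated)
Conditions: Me3Al (2 equiv), Cp2ZrCl2 (0.25 equiv), CH2Cl2, 0 °C → rt; volatiles off; n-BuLi, THF–hexane, −78 °C; CO2, −78 °C → rt; 1 M HCl
Reagents that add atoms: trimethylaluminium C[Al](C)C; carbon dioxide O=C=O
Why: Negishi zirconium-catalysed methylalumination adds CH3 and Al syn across the terminal alkyne with Al on the terminal carbon, and carboxylation of the derived alanate proceeds with retention, so the acid should form as the (E)-isomer with C20 cis to the carboxyl carbon C11.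

Step 2
Reactants: 4 (E)-6-chloro-3-methylhex-2-enoic acid; 5 (R)-4-benzyloxazolidin-2-one
Product: 7 (R)-4-benzyl-3-[(E)-6-chloro-3-methylhex-2-enoyl]oxazolidin-2-one, via mixed pivalic anhydride 6 (not isolated)
Conditions: PivCl, Et3N, THF, −20 °C; then 5, LiCl, −20 °C → rt
Reagents that add atoms: none
Why: Evans N-acylation through the mixed pivalic anhydride (Et3N/LiCl protocol) occurs at the less hindered enoyl carbonyl under conditions too mild to deconjugate or isomerise the trisubstituted alkene.

Step 3
Reactants: 7 (R)-4-benzyl-3-[(E)-6-chloro-3-methylhex-2-enoyl]oxazolidin-2-one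
Product: 8 (R)-4-benzyl-3-[(E)-6-iodo-3-methylhex-2-enoyl]oxazolidin-2-one
Conditions: NaI (5 equiv), acetone, reflux
Reagents that add atoms: sodium iodide [Na+].[I-]
Why: Finkelstein exchange at the unhindered primary chloride, driven by precipitation of NaCl, supplies the iodide needed for a low-temperature alkylation.

Step 4
Reactants: 9 3-[(tert-butyldimethylsilyl)oxy]propanal
Product: 10 (E)-5-[(tert-butyldimethylsilyl)oxy]pent-2-enal
Conditions: Ph3P=CHCHO, toluene, 80 °C
Reagents that add atoms: (triphenylphosphoranylidene)acetaldehyde O=CC=P(c1ccccc1)(c1ccccc1)c1ccccc1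
Why: Wittig olefination with the stabilised formylmethylene ylide gives the (E)-enal and stops after one homologation because the conjugated product is less electrophilic than the saturated aldehyde.

Step 5
Reactants: 10 (E)-5-[(tert-butyldimethylsilyl)oxy]pent-2-enal; 11 dimethyl malonate
Product: 12 dimethyl 2-[(2E)-5-[(tert-butyldimethylsilyl)oxy]pent-2-en-1-ylidene]malonate
Conditions: TiCl4, pyridine, THF, 0 °C → rt
Reagents that add atoms: none
Why: Knoevenagel condensation under Lehnert conditions (TiCl4/pyridine) converts the enal into the dienylidene malonate without disturbing the (E)-C6=C7 alkene or the silyl ether.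

Step 6
Reactants: 12 dimethyl 2-[(2E)-5-[(tert-butyldimethylsilyl)oxy]pent-2-en-1-ylidene]malonate; 8 (R)-4-benzyl-3-[(E)-6-iodo-3-methylhex-2-enoyl]oxazolidin-2-one
Product: 14 trienimide dimethyl 2-[(4E)-4-methyl-6-oxo-6-Xc-hex-4-en-1-yl]-2-[(1E,3E)-5-(TBSO)penta-1,3-dien-1-yl]malonate, via potassium trienolate 13 (not isolated)
Conditions: KHMDS (1.05 equiv), THF, −78 °C; then 8, DMPU, −78 → 0 °C
Reagents that add atoms: none
Why: Deconjugative alkylation of an alkylidene malonate: deprotonation at the ε-CH2 (C8) gives a pentadienyl-malonate anion that the primary iodide alkylates at the malonate carbon C4, forming C3–C4 and the quaternary carbon and leaving the C5=C6–C7=C8 diene out of conjugation, its (E,E) geometry following from the extended W-shaped anion.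

Step 7
Reactants: 14 trienimide dimethyl 2-[(4E)-4-methyl-6-oxo-6-Xc-hex-4-en-1-yl]-2-[(1E,3E)-5-(TBSO)penta-1,3-dien-1-yl]malonate
Product: 16 Diels–Alder adduct (Δ6-trans-octalin; 4,4-bis(methoxycarbonyl); 10α-CH3; 5β-H; 8α-CH2OTBS; 9α-C(=O)Xc), via aluminium chelate 15 (not isolated)
Conditions: Me2AlCl (3 equiv), CH2Cl2, −30 → 0 °C
Reagents that add atoms: none
Why: Two-point chelation of both imide carbonyls by a Me2Al+ fragment locks the enoyl unit s-cis and lowers its LUMO, and a concerted, asynchronous [4+2] cycloaddition with the tethered (E,E)-diene then forms C5–C10 and C8–C9, the closest known reaction type being the Lewis-acid-promoted, oxazolidinone-controlled intramolecular Diels–Alder reaction of (E,E,E)-2,8,10-trienoyl imides (1,7,9-decatriene type). Ring B (C5–C10) is closed by the cycloaddition itself as the new cyclohexene, and ring A (C1–C5, C10) is closed by the same C5–C10 bond through the four-atom C1–C4 tether in a chair-like arrangement, exo with respect to both reacting π bonds and helped by the gem-diester at C4 (Thorpe–Ingold effect). C10 and C9 take their absolute configuration from the auxiliary, whose benzyl group blocks one face of the chelated dienophile so that the diene adds to the opposite (C9-re) face, and their cis C20/C11 relation from the (E)-alkene. C5 follows from the endo transition state (imide carbonyl under the diene, tether exo), which places H-5 anti to C20 and gives the trans ring fusion, and C8 follows from the (E)-C7=C8 geometry, which puts C17 cis to C11 and C20 (axial, 8-epi). The step needs endo-over-exo and π-facial selectivity, the first secured by the chelated Lewis acid and the chair-like tether and the second by the benzyl group, while the suprafacial addition transfers both alkene geometries unchanged. The trisubstituted dienophile is the slow element, hence the cationic aluminium chelate and the excess of Lewis acid, one equivalent of which is expected to be held by the malonate.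

Step 8
Reactants: 16 Diels–Alder adduct (Δ6-trans-octalin imide)
Product: 17 saturated imide (trans-decalin; 4,4-bis(methoxycarbonyl); 10α-CH3; 5β-H; 8α-CH2OTBS; 9α-C(=O)Xc)
Conditions: H2 (1 atm), 10% Pd/C, EtOAc, rt
Reagents that add atoms: none
Why: Heterogeneous catalytic hydrogenation saturates the cis-disubstituted C6=C7 alkene without creating a stereocentre, while the imide, esters, silyl ether and C-benzyl group are inert.

Step 9
Reactants: 17 saturated imide
Product: 18 8-epi triol (trans-decalin; 4,4-bis(hydroxymethyl); 9α-CH2OH; 8α-CH2OTBS; 10α-CH3; 5β-H)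
Conditions: LiAlH4 (5 equiv), THF, 0 °C → rt; Fieser work-up
Reagents that add atoms: none
Why: Hydride reduction with LiAlH4 cleaves the N-acyl oxazolidinone at the exocyclic carbonyl to the C11 alcohol and reduces both malonate esters to the C18/C19 diol in one operation, leaving the primary TBS ether and the four stereocentres untouched.

Step 10
Reactants: 18 8-epi triol
Product: 19 acetonide alcohol (C18/C19 diol as 2,2-dimethyl-1,3-dioxane spiro at C4; 9α-CH2OH free; 8α-CH2OTBS)
Conditions: Me2C(OMe)2, PPTS (cat.), acetone, rt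
Reagents that add atoms: 2,2-dimethoxypropane COC(C)(C)OC
Why: Acid-catalysed transacetalisation places the isopropylidene group on the gem-bis(hydroxymethyl) unit as a six-membered 1,3-dioxane, the only unstrained cyclic acetal open to the triol, so C11–OH stays free.

Step 11
Reactants: 19 acetonide alcohol
Product: 20 C11 aldehyde (9α-CHO; 8α-CH2OTBS; C4 spiro-acetonide)
Conditions: Dess–Martin periodinane (1.3 equiv), CH2Cl2, 0 °C → rt
Reagents that add atoms: none
Why: Dess–Martin oxidation of the hindered primary alcohol gives the aldehyde under non-basic conditions that do not epimerise C9.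

Step 12
Reactants: 20 C11 aldehyde
Product: 21 vinyl compound (9α-CH=CH2; 8α-CH2OTBS; C4 spiro-acetonide)
Conditions: Ph3PCH3Br, KOt-Bu, THF, 0 °C; then 20, 0 °C → rt
Reagents that add atoms: methyltriphenylphosphonium bromide C[P+](c1ccccc1)(c1ccccc1)c1ccccc1.[Br-]
Why: Wittig methylenation with the pre-formed ylide converts the hindered aldehyde into the C11=C12 vinyl group faster than enolisation at C9, whose substituent is in any case already equatorial.

Step 13
Reactants: 21 vinyl compound
Product: 22 8-epi alcohol (9α-CH=CH2; 8α-CH2OH axial; C4 spiro-acetonide)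
Conditions: TBAF, THF, rt
Reagents that add atoms: none
Why: Fluoride-mediated desilylation frees C17–OH, while the acetonide and the alkene are inert to TBAF.

Step 14
Reactants: 22 8-epi alcohol
Product: 23 8-epi aldehyde (9α-CH=CH2; 8α-CHO axial; C4 spiro-acetonide)
Conditions: Dess–Martin periodinane (1.3 equiv), CH2Cl2, 0 °C → rt
Reagents that add atoms: none
Why: Dess–Martin oxidation gives the C17 aldehyde as the only carbonyl group of the molecule, so that C8–H becomes the only acidic C–H.

Step 15
Reactants: 23 8-epi aldehyde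
Product: 25 8β-hydroxymethyl 9α-vinyl acetonide (C17 equatorial; trans to the vinyl group), via 8β-aldehyde 24 (not isolated)
Conditions: K2CO3, MeOH, rt; then NaBH4, 0 °C
Reagents that add atoms: none
Why: Base-mediated epimerisation through the enolate moves the axial C8 formyl group, which clashes 1,3-diaxially with C20, to the equatorial 8β position trans to the C9 vinyl group under thermodynamic control, and borohydride reduction in the same flask fixes this configuration as the primary alcohol.

Step 16
Reactants: 25 8β-hydroxymethyl 9α-vinyl acetonide; 26 3-bromofuran-2(5H)-one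
Product: 28 target 18,19-acetonide (3-alkylfuran-2(5H)-one; 8β-CH2OH; C4 spiro-acetonide), via bis-boryl adduct 27 (not isolated)
Conditions: 9-BBN (3 equiv), THF, rt; then 26, PdCl2(dppf) (10 mol %), AsPh3, K3PO4 (aq), DMF, rt
Reagents that add atoms: none
Why: Anti-Markovnikov hydroboration of the monosubstituted alkene with 9-BBN (a further equivalent being taken up by the hydroxyl group as a borinate) followed by B-alkyl Suzuki–Miyaura coupling at the α-bromo enoate C(sp2)–Br bond forms C12–C13 and installs the butenolide as a finished ring under a mild phosphate base.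

Step 17
Reactants: 28 target 18,19-acetonide
Product: 29 3-{2-[(1R,2S,4aS,8aS)-2,5,5-tris(hydroxymethyl)-8a-methyldecahydronaphthalen-1-yl]ethyl}furan-2(5H)-one
Conditions: 1 M HCl, THF, rt
Reagents that add atoms: none
Why: Acid-catalysed acetal hydrolysis releases the C18/C19 diol, and the butenolide and all stereocentres are stable to dilute aqueous acid.

**Compound list**

1 | 5-chloropent-1-yne | C#CCCCCl | starting material
2 | (E)-(5-chloro-2-methylpent-1-en-1-yl)dimethylalane | C/C(CCCCl)=C\[Al](C)C | intermediate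
3 | lithium butyl[(E)-5-chloro-2-methylpent-1-en-1-yl]dimethylaluminate | [Li+].CCCC[Al-](C)(C)/C=C(\C)CCCCl | intermediate
4 | (E)-6-chloro-3-methylhex-2-enoic acid | C/C(CCCCl)=C\C(=O)O | intermediate
5 | (R)-4-benzyloxazolidin-2-one | O=C1N[C@H](Cc2ccccc2)CO1 | starting material
6 | (E)-6-chloro-3-methylhex-2-enoic pivalic anhydride | C/C(CCCCl)=C\C(=O)OC(=O)C(C)(C)C | intermediate
7 | (R)-4-benzyl-3-[(E)-6-chloro-3-methylhex-2-enoyl]oxazolidin-2-one | C/C(CCCCl)=C\C(=O)N1C(=O)OC[C@H]1Cc1ccccc1 | intermediate
8 | (R)-4-benzyl-3-[(E)-6-iodo-3-methylhex-2-enoyl]oxazolidin-2-one | C/C(CCCI)=C\C(=O)N1C(=O)OC[C@H]1Cc1ccccc1 | intermediate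
9 | 3-[(tert-butyldimethylsilyl)oxy]propanal | O=CCCO[Si](C)(C)C(C)(C)C | starting material
10 | (E)-5-[(tert-butyldimethylsilyl)oxy]pent-2-enal | O=C/C=C/CCO[Si](C)(C)C(C)(C)C | intermediate
11 | dimethyl malonate | COC(=O)CC(=O)OC | starting material
12 | dimethyl 2-[(2E)-5-[(tert-butyldimethylsilyl)oxy]pent-2-en-1-ylidene]malonate | COC(=O)C(C(=O)OC)=C/C=C/CCO[Si](C)(C)C(C)(C)C | intermediate
13 | potassium trienolate of dimethyl 2-[(1E,3E)-5-(TBSO)penta-1,3-dien-1-yl]malonate | COC(=O)C(/C=C/C=C/CO[Si](C)(C)C(C)(C)C)=C([O-])OC.[K+] | intermediate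
14 | trienimide: dimethyl 2-{(4E)-6-[(R)-4-benzyl-2-oxooxazolidin-3-yl]-4-methyl-6-oxohex-4-en-1-yl}-2-[(1E,3E)-5-[(tert-butyldimethylsilyl)oxy]penta-1,3-dien-1-yl]malonate | C/C(=C\C(=O)N1C(=O)OC[C@H]1Cc1ccccc1)CCCC(C(=O)OC)(C(=O)OC)/C=C/C=C/CO[Si](C)(C)C(C)(C)C | intermediate
15 | dimethylaluminium chelate of 14 (both imide carbonyls on Al; dimethyldichloroaluminate counter-ion) | C/C(CCCC(C(=O)OC)(C(=O)OC)/C=C/C=C/CO[Si](C)(C)C(C)(C)C)=C\C1=[O+][Al-](C)(C)[O+]=C2OC[C@@H](Cc3ccccc3)N12.C[Al-](C)(Cl)Cl | intermediate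
16 | Diels–Alder adduct: Δ6-trans-octalin; 4,4-bis(methoxycarbonyl); 10α-CH3; 5β-H; 8α-CH2OTBS (cis to C20); 9α-C(=O)Xc | C[C@@]12CCCC(C(=O)OC)(C(=O)OC)[C@H]1C=C[C@@H](CO[Si](C)(C)C(C)(C)C)[C@H]2C(=O)N1C(=O)OC[C@H]1Cc1ccccc1 | intermediate
17 | saturated imide: 6,7-dihydro derivative of 16 | C[C@@]12CCCC(C(=O)OC)(C(=O)OC)[C@H]1CC[C@@H](CO[Si](C)(C)C(C)(C)C)[C@H]2C(=O)N1C(=O)OC[C@H]1Cc1ccccc1 | intermediate
18 | 8-epi triol: 4,4-bis(hydroxymethyl); 9α-CH2OH; 8α-CH2OTBS; 10α-CH3; 5β-H | C[C@@]12CCCC(CO)(CO)[C@H]1CC[C@@H](CO[Si](C)(C)C(C)(C)C)[C@H]2CO | intermediate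
19 | acetonide alcohol: C18/C19 as 2,2-dimethyl-1,3-dioxane spiro at C4; 9α-CH2OH; 8α-CH2OTBS | C[C@@]12CCCC3(COC(C)(C)OC3)[C@H]1CC[C@@H](CO[Si](C)(C)C(C)(C)C)[C@H]2CO | intermediate
20 | C11 aldehyde: 9α-CHO; 8α-CH2OTBS; C4 spiro-acetonide | C[C@@]12CCCC3(COC(C)(C)OC3)[C@H]1CC[C@@H](CO[Si](C)(C)C(C)(C)C)[C@H]2C=O | intermediate
21 | vinyl compound: 9α-CH=CH2; 8α-CH2OTBS; C4 spiro-acetonide | C[C@@]12CCCC3(COC(C)(C)OC3)[C@H]1CC[C@@H](CO[Si](C)(C)C(C)(C)C)[C@H]2C=C | intermediate
22 | 8-epi alcohol: 9α-CH=CH2; 8α-CH2OH (axial); C4 spiro-acetonide | C[C@@]12CCCC3(COC(C)(C)OC3)[C@H]1CC[C@@H](CO)[C@H]2C=C | intermediate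
23 | 8-epi aldehyde: 9α-CH=CH2; 8α-CHO (axial); C4 spiro-acetonide | C[C@@]12CCCC3(COC(C)(C)OC3)[C@H]1CC[C@@H](C=O)[C@H]2C=C | intermediate
24 | 8β-aldehyde: 9α-CH=CH2; 8β-CHO (equatorial); C4 spiro-acetonide | C[C@@]12CCCC3(COC(C)(C)OC3)[C@H]1CC[C@H](C=O)[C@H]2C=C | intermediate
25 | 8β-hydroxymethyl 9α-vinyl acetonide | C[C@@]12CCCC3(COC(C)(C)OC3)[C@H]1CC[C@H](CO)[C@H]2C=C | intermediate
26 | 3-bromofuran-2(5H)-one | O=C1OCC=C1Br | starting material
27 | bis-boryl adduct: C12–B(9-BBN) and C17–O–B(9-BBN) | C[C@@]12CCCC3(COC(C)(C)OC3)[C@H]1CC[C@H](COB1C3CCCC1CCC3)[C@H]2CCB1C2CCCC1CCC2 | intermediate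
28 | target 18,19-acetonide | C[C@@]12CCCC3(COC(C)(C)OC3)[C@H]1CC[C@H](CO)[C@H]2CCC1=CCOC1=O | intermediate
29 | 3-{2-[(1R,2S,4aS,8aS)-2,5,5-tris(hydroxymethyl)-8a-methyldecahydronaphthalen-1-yl]ethyl}furan-2(5H)-one (labdane numbering 5S,8S,9R,10S) | C[C@@]12CCCC(CO)(CO)[C@H]1CC[C@H](CO)[C@H]2CCC1=CCOC1=O | target

**Step count and risks**

Total steps: 17. Longest linear sequence: 15 (steps 1–3, then 6–17); the second branch (steps 4–5) joins at step 6.

Steps most likely to fail:

Step 7. Cycloaddition of the trisubstituted dienophile may be too slow at temperatures the aluminium Lewis acid allows. Ionisation of the dienylic silyl ether, binding of the Lewis acid by the malonate, and loss of endo and facial selectivity on warming would then compete. The fallback replaces auxiliary control by catalyst control; it sets out from acid 4 and comes back at triol 18. Acid 4 is acylated onto achiral oxazolidin-2-one by the step 2 protocol to give 3-[(E)-6-chloro-3-methylhex-2-enoyl]oxazolidin-2-one F1. Halide exchange as in step 3 gives 3-[(E)-6-iodo-3-methylhex-2-enoyl]oxazolidin-2-one F2, and alkylation of trienolate 13 as in step 6 gives the achiral trienimide F3. A cationic Cu(II)–bis(oxazoline) catalyst, [Cu((S,S)-t-Bu-box)](SbF6)2 (10 mol %, CH2Cl2, rt), binds only the imide in a square-planar chelate and by that model leaves the same C9-re face open; it should give the achiral-imide octalin adduct F4. Hydrogenation as in step 8 gives the achiral-imide decalin F5, and LiAlH4 as in step 9 gives 18.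

Step 6. The pentadienyl-malonate anion may expel silyloxide (1,6-elimination), be alkylated at C6 or C8 instead of C4, or give a diene of mixed geometry. The fallback assembles the diene by cross-coupling after the quaternary carbon is in place; it sets out from iodide 8 and malonate 11 and comes back at 14. The sodium salt of 11 (NaH, excess 11, THF–DMF) is alkylated by 8 to the monoalkyl malonate F6. Its potassium enolate (KHMDS, THF, −78 °C) is ethynylated with ethynyl(phenyl)iodonium tetrafluoroborate to the α-ethynyl malonate F7. Palladium-catalysed hydrostannation (Bu3SnH, PdCl2(PPh3)2, THF) gives the (E)-vinylstannane F8. Stille coupling with (E)-tert-butyl[(3-iodoprop-2-en-1-yl)oxy]dimethylsilane (Pd2(dba)3, AsPh3, NMP) then gives 14, with both alkene geometries carried in by the coupling partners.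

Step 16. Ring opening or double-bond migration of the bromobutenolide under aqueous base, and protodeboronation of the hindered alkylborane, may outrun transmetalation. The fallback builds the butenolide by enolate alkylation and sulfoxide elimination; it sets out from 25 and comes back at 29. Alcohol 25 is silylated (TBSCl, imidazole, DMF) to the 17-O-TBS ether F9. Hydroboration–oxidation (9-BBN; NaOH, H2O2) gives the C12 alcohol F10, and Appel iodination (I2, PPh3, imidazole) gives the C12 iodide F11. The lithium enolate of 3-(phenylthio)dihydrofuran-2(3H)-one (LDA, THF–HMPA, −78 °C → rt) is alkylated by F11 to the α-phenylthio lactone F12. Oxidation (mCPBA, CH2Cl2, −78 °C) gives the sulfoxide F13, and thermal syn-elimination (toluene, 110 °C) gives the doubly protected butenolide F14. The acid treatment of step 17 then removes the silyl ether and the acetonide to give 29.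

**Further compounds**

F1 | step 7 | 3-[(E)-6-chloro-3-methylhex-2-enoyl]oxazolidin-2-one | C/C(CCCCl)=C\C(=O)N1CCOC1=O
F2 | step 7 | 3-[(E)-6-iodo-3-methylhex-2-enoyl]oxazolidin-2-one | C/C(CCCI)=C\C(=O)N1CCOC1=O
F3 | step 7 | achiral trienimide: dimethyl 2-[(4E)-4-methyl-6-oxo-6-(2-oxooxazolidin-3-yl)hex-4-en-1-yl]-2-[(1E,3E)-5-(TBSO)penta-1,3-dien-1-yl]malonate | C/C(=C\C(=O)N1CCOC1=O)CCCC(C(=O)OC)(C(=O)OC)/C=C/C=C/CO[Si](C)(C)C(C)(C)C
F4 | step 7 | achiral-imide octalin adduct (as 16 with oxazolidin-2-one in place of Xc) | C[C@@]12CCCC(C(=O)OC)(C(=O)OC)[C@H]1C=C[C@@H](CO[Si](C)(C)C(C)(C)C)[C@H]2C(=O)N1CCOC1=O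
F5 | step 7 | achiral-imide decalin (6,7-dihydro F4) | C[C@@]12CCCC(C(=O)OC)(C(=O)OC)[C@H]1CC[C@@H](CO[Si](C)(C)C(C)(C)C)[C@H]2C(=O)N1CCOC1=O
F6 | step 6 | monoalkyl malonate: dimethyl 2-[(4E)-4-methyl-6-oxo-6-Xc-hex-4-en-1-yl]malonate | C/C(CCCC(C(=O)OC)C(=O)OC)=C\C(=O)N1C(=O)OC[C@H]1Cc1ccccc1
F7 | step 6 | α-ethynyl malonate: dimethyl 2-ethynyl-2-[(4E)-4-methyl-6-oxo-6-Xc-hex-4-en-1-yl]malonate | C/C(CCCC(C#C)(C(=O)OC)C(=O)OC)=C\C(=O)N1C(=O)OC[C@H]1Cc1ccccc1
F8 | step 6 | (E)-vinylstannane: dimethyl 2-[(4E)-4-methyl-6-oxo-6-Xc-hex-4-en-1-yl]-2-[(E)-2-(tributylstannyl)ethenyl]malonate | C/C(CCCC(/C=C/[Sn](CCCC)(CCCC)CCCC)(C(=O)OC)C(=O)OC)=C\C(=O)N1C(=O)OC[C@H]1Cc1ccccc1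
F9 | step 16 | 17-O-TBS ether of 25 | C[C@@]12CCCC3(COC(C)(C)OC3)[C@H]1CC[C@H](CO[Si](C)(C)C(C)(C)C)[C@H]2C=C
F10 | step 16 | C12 alcohol (9α-CH2CH2OH; 8β-CH2OTBS; C4 spiro-acetonide) | C[C@@]12CCCC3(COC(C)(C)OC3)[C@H]1CC[C@H](CO[Si](C)(C)C(C)(C)C)[C@H]2CCO
F11 | step 16 | C12 iodide (9α-CH2CH2I; 8β-CH2OTBS; C4 spiro-acetonide) | C[C@@]12CCCC3(COC(C)(C)OC3)[C@H]1CC[C@H](CO[Si](C)(C)C(C)(C)C)[C@H]2CCI
F12 | step 16 | α-phenylthio lactone (3-alkyl-3-(phenylthio)dihydrofuran-2(3H)-one; mixture at the lactone α-carbon) | C[C@@]12CCCC3(COC(C)(C)OC3)[C@H]1CC[C@H](CO[Si](C)(C)C(C)(C)C)[C@H]2CCC1(Sc2ccccc2)CCOC1=O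
F13 | step 16 | sulfoxide of F12 | C[C@@]12CCCC3(COC(C)(C)OC3)[C@H]1CC[C@H](CO[Si](C)(C)C(C)(C)C)[C@H]2CCC1(S(=O)c2ccccc2)CCOC1=O
F14 | step 16 | doubly protected butenolide (17-O-TBS 18,19-O-isopropylidene derivative of 29) | C[C@@]12CCCC3(COC(C)(C)OC3)[C@H]1CC[C@H](CO[Si](C)(C)C(C)(C)C)[C@H]2CCC1=CCOC1=O
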